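**Plan**

- Retrosynthesis: the seven O–methyl bonds are cut first, then the C5 vinyl C=C bond (to a C5 aldehyde and a benzylphosphonate), then the C2–aryl and C3–aryl bonds across the furan C2=C3 bond, and last the furan ring back to an iodophenol and an acetylene.
- Forward: the benzo ring is bought as a 4-hydroxy-2-methoxybenzoate, the furan ring is closed by Sonogashira coupling and 5-endo cyclisation, both aryl rings are added to the furan bond in one dearomatising palladium step, and the stilbene arm is joined last, before global demethylation.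
- Enabling feature: in the 5,6-disubstituted benzofuran the C2=C3 bond of the furan ring, flanked by O1 and by C3a of the benzo ring, has little aromatic stabilisation and reacts as a cyclic aryl enol ether, taking aryl at C2 and palladium at benzylic C3.
- Stereochemistry: C3 (S) comes from ligand-controlled face selection in that step; C2 is formed cis (R) and is then inverted to S (trans) by acid through reversible C2–O1 ionisation; the E alkene comes from the Horner–Wadsworth–Emmons reaction.

Key step: step 5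

Assumption: the (S)-configured pyridine-oxazoline is taken to direct arylation to the face of the furan bond that gives (3S); if a trial run shows the opposite sense, the (R)-ligand is used with no other change.

**Step 1**
Reactants: 1 methyl 4-hydroxy-2-methoxybenzoate
Product: 2 methyl 4-hydroxy-5-iodo-2-methoxybenzoate
Conditions: NIS (1.05 equiv), TFA (10 mol%), MeCN, 0 → 23 °C
Reagents that add atoms: N-iodosuccinimide, O=C1CCC(=O)N1I
Why: Electrophilic aromatic iodination should go to C5, which is ortho to the hydroxyl and para to the methoxy group, while the other ortho position (C3) is hindered between two oxygen substituents.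

**Step 2**
Reactants: 2 methyl 4-hydroxy-5-iodo-2-methoxybenzoate; 3 ethynyltrimethylsilane
Product: 4 methyl 4-hydroxy-2-methoxy-5-[(trimethylsilyl)ethynyl]benzoate
Conditions: PdCl2(PPh3)2 (2 mol%), CuI (4 mol%), Et3N, THF, 23 °C
Reagents that add atoms: none
Why: Sonogashira coupling of an aryl iodide with a free ortho hydroxyl proceeds at room temperature, and the silyl cap prevents a second coupling.

**Step 3**
Reactants: 4 methyl 4-hydroxy-2-methoxy-5-[(trimethylsilyl)ethynyl]benzoate
Product: 6 methyl 6-methoxy-1-benzofuran-5-carboxylate, via ethynylphenol 5 (not isolated)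
Conditions: K2CO3 (0.3 equiv), MeOH, 23 °C; then CuI (10 mol%), Et3N, 65 °C, argon
Reagents that add atoms: none
Why: Methanolic carbonate removes the alkynyl silyl group and the o-ethynylphenol, made acidic by the para ester, should undergo CuI-promoted 5-endo-dig hydroalkoxylation, a standard benzofuran annulation.

**Step 4**
Reactants: 7 3,4-dimethoxyaniline
Product: 8 3,4-dimethoxybenzenediazonium tetrafluoroborate
Conditions: NaNO2, 48% aq HBF4, H2O, 0 °C; precipitate washed with cold Et2O
Reagents that add atoms: sodium nitrite, [Na+].[O-]N=O; tetrafluoroboric acid, [H+].F[B-](F)(F)F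
Why: Diazotisation of an electron-rich aniline gives a tetrafluoroborate salt that precipitates and can be stored cold.

**Step 5**
Reactants: 6 methyl 6-methoxy-1-benzofuran-5-carboxylate; 8 3,4-dimethoxybenzenediazonium tetrafluoroborate; 9 3,5-dimethoxyphenylboronic acid
Product: 10 methyl (2R,3S)-2-(3,4-dimethoxyphenyl)-3-(3,5-dimethoxyphenyl)-6-methoxy-2,3-dihydro-1-benzofuran-5-carboxylate (cis)
Conditions: Pd2(dba)3 (5 mol%), (S)-4-tert-butyl-2-[5-(trifluoromethyl)pyridin-2-yl]-4,5-dihydrooxazole (12 mol%), 2,6-di-tert-butyl-4-methylpyridine (2 equiv), DMA, 0 → 23 °C; 8 (2 equiv) and 9 (2.5 equiv) added in parallel over 6 h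
Reagents that add atoms: none
Why: Proposed new method: oxidative addition of 8 to zerovalent palladium gives a cationic arylpalladium on the chiral pyridine-oxazoline, which adds syn across the furan C2=C3 bond of 6 with the veratryl group on the oxygen-bearing C2 and the metal on C3, where the benzo ring holds it as an η3-benzyl complex until 9 transmetalates and C–C reductive elimination with retention delivers the 3,5-dimethoxyphenyl group to C3. The closest known reaction types are the three-component 1,2-diarylation of vinylarenes and dienes with arenediazonium salts and arylboronic acids, the Heck–Matsuda C2 arylation of benzofurans that ends in rearomatisation, and intramolecular dearomative Heck/Suzuki cascades of indoles and benzofurans; the intermolecular capture of the dearomatised benzylpalladium is the untested part. No ring is closed. C3 (S) is set by the ligand, which selects the face of the furan bond that is arylated, and C2 (R) follows from the suprafacial addition and the retentive reductive elimination, which place the two aryl groups cis. The step needs aryl-to-C2 regiochemistry, insertion faster than direct biaryl coupling of 8 with 9, and capture faster than rearomatisation: O1 polarises the enol-ether bond and the benzo ring stabilises palladium at C3, feeding 8 and 9 slowly into a solution rich in 6 without a boronate-forming base keeps transmetalation of the free arylpalladium slow, and in the insertion product the C2–H bond lies anti to palladium while the C2–O1 bond is held out of plane by the ring, so no syn β-hydride or β-alkoxide elimination is available. The hindered pyridine only traps HBF4, so the acid-labile benzylic C2–O1 bond of 10 should not ionise before isolation.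

**Step 6**
Reactants: 10 methyl (2R,3S)-2-(3,4-dimethoxyphenyl)-3-(3,5-dimethoxyphenyl)-6-methoxy-2,3-dihydro-1-benzofuran-5-carboxylate
Product: 11 methyl (2S,3S)-2-(3,4-dimethoxyphenyl)-3-(3,5-dimethoxyphenyl)-6-methoxy-2,3-dihydro-1-benzofuran-5-carboxylate (trans)
Conditions: TFA (10 equiv), CH2Cl2, 0 → 23 °C, dilute
Reagents that add atoms: none
Why: Acid-mediated epimerisation of a cis-2-aryl-2,3-dihydrobenzofuran: the C2–O1 bond ionises reversibly (p-methoxybenzylic cation, phenol leaving group bearing a para ester) and re-closes to the more stable trans ring, so C2 becomes S while C3, which is not part of the ionising bond, keeps its S configuration.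

**Step 7**
Reactants: 11 methyl (2S,3S)-2-(3,4-dimethoxyphenyl)-3-(3,5-dimethoxyphenyl)-6-methoxy-2,3-dihydro-1-benzofuran-5-carboxylate
Product: 12 [(2S,3S)-2-(3,4-dimethoxyphenyl)-3-(3,5-dimethoxyphenyl)-6-methoxy-2,3-dihydro-1-benzofuran-5-yl]methanol
Conditions: LiAlH4, THF, 0 °C; Fieser work-up
Reagents that add atoms: none
Why: Hydride reduction of an aryl methyl ester to the benzyl alcohol, with no other reducible group in 11.

**Step 8**
Reactants: 12 [(2S,3S)-2-(3,4-dimethoxyphenyl)-3-(3,5-dimethoxyphenyl)-6-methoxy-2,3-dihydro-1-benzofuran-5-yl]methanol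
Product: 13 (2S,3S)-2-(3,4-dimethoxyphenyl)-3-(3,5-dimethoxyphenyl)-6-methoxy-2,3-dihydro-1-benzofuran-5-carbaldehyde
Conditions: MnO2 (activated, excess), CH2Cl2, 23 °C
Reagents that add atoms: none
Why: MnO2 oxidises the electron-rich benzylic alcohol to the aldehyde under neutral conditions, which spares the acid-sensitive 2,4-dialkoxybenzyl alcohol and the C2–O1 bond.

**Step 9**
Reactants: 13 (2S,3S)-2-(3,4-dimethoxyphenyl)-3-(3,5-dimethoxyphenyl)-6-methoxy-2,3-dihydro-1-benzofuran-5-carbaldehyde; 14 diethyl (3,5-dimethoxybenzyl)phosphonate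
Product: 15 (2S,3S)-2-(3,4-dimethoxyphenyl)-3-(3,5-dimethoxyphenyl)-5-[(E)-2-(3,5-dimethoxyphenyl)ethenyl]-6-methoxy-2,3-dihydro-1-benzofuran
Conditions: KOtBu, THF, 0 → 23 °C
Reagents that add atoms: none
Why: Horner–Wadsworth–Emmons olefination of a non-enolisable aromatic aldehyde with a benzylphosphonate anion should give the E-stilbene, and neither ring stereocentre is acidic enough to be touched by the base.

**Step 10**
Reactants: 15 (2S,3S)-2-(3,4-dimethoxyphenyl)-3-(3,5-dimethoxyphenyl)-5-[(E)-2-(3,5-dimethoxyphenyl)ethenyl]-6-methoxy-2,3-dihydro-1-benzofuran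
Product: 16 5-[(E)-2-[(2S,3S)-2-(3,4-dihydroxyphenyl)-3-(3,5-dihydroxyphenyl)-6-hydroxy-2,3-dihydro-1-benzofuran-5-yl]ethenyl]benzene-1,3-diol
Conditions: BBr3 (12 equiv), CH2Cl2, −78 → 0 °C; ice-water quench
Reagents that add atoms: none
Why: BBr3 cleaves all seven aryl methyl ethers (Lewis acid adduct, then bromide attack at methyl); any ionisation at C2 should re-close to the trans ring already in place, and C3 is untouched.

**Compound list**

1 | methyl 4-hydroxy-2-methoxybenzoate | COC(=O)c1ccc(O)cc1OC | starting material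
2 | methyl 4-hydroxy-5-iodo-2-methoxybenzoate | COC(=O)c1cc(I)c(O)cc1OC | intermediate
3 | ethynyltrimethylsilane | C#C[Si](C)(C)C | starting material
4 | methyl 4-hydroxy-2-methoxy-5-[(trimethylsilyl)ethynyl]benzoate | COC(=O)c1cc(C#C[Si](C)(C)C)c(O)cc1OC | intermediate
5 | methyl 5-ethynyl-4-hydroxy-2-methoxybenzoate | COC(=O)c1cc(C#C)c(O)cc1OC | intermediate
6 | methyl 6-methoxy-1-benzofuran-5-carboxylate | COC(=O)c1cc2ccoc2cc1OC | intermediate
7 | 3,4-dimethoxyaniline | Nc1ccc(OC)c(OC)c1 | starting material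
8 | 3,4-dimethoxybenzenediazonium tetrafluoroborate | COc1ccc([N+]#N)cc1OC.F[B-](F)(F)F | intermediate
9 | 3,5-dimethoxyphenylboronic acid | OB(O)c1cc(OC)cc(OC)c1 | starting material
10 | methyl (2R,3S)-2-(3,4-dimethoxyphenyl)-3-(3,5-dimethoxyphenyl)-6-methoxy-2,3-dihydro-1-benzofuran-5-carboxylate (cis) | COC(=O)c1cc2c(cc1OC)O[C@@H](c1ccc(OC)c(OC)c1)[C@H]2c1cc(OC)cc(OC)c1 | intermediate
11 | methyl (2S,3S)-2-(3,4-dimethoxyphenyl)-3-(3,5-dimethoxyphenyl)-6-methoxy-2,3-dihydro-1-benzofuran-5-carboxylate (trans) | COC(=O)c1cc2c(cc1OC)O[C@H](c1ccc(OC)c(OC)c1)[C@H]2c1cc(OC)cc(OC)c1 | intermediate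
12 | [(2S,3S)-2-(3,4-dimethoxyphenyl)-3-(3,5-dimethoxyphenyl)-6-methoxy-2,3-dihydro-1-benzofuran-5-yl]methanol | OCc1cc2c(cc1OC)O[C@H](c1ccc(OC)c(OC)c1)[C@H]2c1cc(OC)cc(OC)c1 | intermediate
13 | (2S,3S)-2-(3,4-dimethoxyphenyl)-3-(3,5-dimethoxyphenyl)-6-methoxy-2,3-dihydro-1-benzofuran-5-carbaldehyde | O=Cc1cc2c(cc1OC)O[C@H](c1ccc(OC)c(OC)c1)[C@H]2c1cc(OC)cc(OC)c1 | intermediate
14 | diethyl (3,5-dimethoxybenzyl)phosphonate | CCOP(=O)(Cc1cc(OC)cc(OC)c1)OCC | starting material
15 | (2S,3S)-2-(3,4-dimethoxyphenyl)-3-(3,5-dimethoxyphenyl)-5-[(E)-2-(3,5-dimethoxyphenyl)ethenyl]-6-methoxy-2,3-dihydro-1-benzofuran | COc1cc(OC)cc(/C=C/c2cc3c(cc2OC)O[C@H](c2ccc(OC)c(OC)c2)[C@H]3c2cc(OC)cc(OC)c2)c1 | intermediate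
16 | 5-[(E)-2-[(2S,3S)-2-(3,4-dihydroxyphenyl)-3-(3,5-dihydroxyphenyl)-6-hydroxy-2,3-dihydro-1-benzofuran-5-yl]ethenyl]benzene-1,3-diol | Oc1cc(O)cc(/C=C/c2cc3c(cc2O)O[C@H](c2ccc(O)c(O)c2)[C@H]3c2cc(O)cc(O)c2)c1 | target

**Count and risks**

Total step count: 10. Longest linear sequence: 9 steps (steps 1, 2, 3, 5, 6, 7, 8, 9, 10 from 1); step 4 is a one-step branch.

Step 5 (dearomative diarylation). The free arylpalladium cation may be consumed by direct cross-coupling of 8 with 9 before it inserts into the furan bond. The benzylpalladium intermediate may rearomatise to a 2-arylbenzofuran before it meets the boronic acid, or the ligand may discriminate the two faces poorly. The fallback uses known chemistry, sets out from 6 and comes back at 10: the two C–aryl bonds are made one after the other on the aromatic benzofuran and the ring is reduced afterwards. Heck–Matsuda-type C2 arylation of 6 with 8 (Pd(OAc)2, MeOH, 50 °C) should give methyl 2-(3,4-dimethoxyphenyl)-6-methoxy-1-benzofuran-5-carboxylate F1. NBS in MeCN should brominate the free C3 position to give methyl 3-bromo-2-(3,4-dimethoxyphenyl)-6-methoxy-1-benzofuran-5-carboxylate F2. Suzuki–Miyaura coupling with 9 (Pd(PPh3)4, K2CO3, dioxane/H2O, 90 °C) should give methyl 2-(3,4-dimethoxyphenyl)-3-(3,5-dimethoxyphenyl)-6-methoxy-1-benzofuran-5-carboxylate F3. Hydrogenation of the furan bond from one face (H2 under pressure, Pd(OH)2 on carbon, EtOAc/AcOH) should give the racemic cis-dihydrobenzofuran ester F4. Preparative chromatography on a chiral stationary phase then separates the (2R,3S) enantiomer, which is 10.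

Step 10 (global demethylation). Under the Lewis acid the electron-rich 2,4-dioxygenated stilbene may ionise and oligomerise, the benzylic C2–O1 bond may open without re-closing, or cleavage of seven ethers may stop short. The fallback sets out from 13 and comes back at 16: the ethers are cleaved before the alkene exists, and the phenols are carried through the olefination as silyl ethers that fluoride removes. BBr3 on 13 should give (2S,3S)-2-(3,4-dihydroxyphenyl)-3-(3,5-dihydroxyphenyl)-6-hydroxy-2,3-dihydro-1-benzofuran-5-carbaldehyde F8, and TBSCl with imidazole in DMF should give the pentakis(tert-butyldimethylsilyl) ether aldehyde F9. The olefination partner is made from commercial 3,5-dihydroxybenzaldehyde. Silylation gives 3,5-bis(tert-butyldimethylsilyloxy)benzaldehyde F10, and NaBH4 gives [3,5-bis(tert-butyldimethylsilyloxy)phenyl]methanol F11. CBr4/PPh3 gives 3,5-bis(tert-butyldimethylsilyloxy)benzyl bromide F12, and an Arbuzov reaction with triethyl phosphite gives diethyl [3,5-bis(tert-butyldimethylsilyloxy)benzyl]phosphonate F13. Horner–Wadsworth–Emmons reaction of F9 with the anion of F13 (NaHMDS, THF, −78 → 0 °C) should give the heptakis(silyl) E-stilbene F14. Et3N·3HF in THF then frees all seven phenols to give 16.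

Step 6 (C2 epimerisation). The open C2 cation may lose the C3 proton to a triarylethene whose reprotonation erodes the C3 configuration, or it may be intercepted by trifluoroacetate and not re-close. The fallback sets out from 10 and comes back at 16: the separate Brønsted-acid step is dropped and the cis series is carried on. The inversion is left to the aprotic Lewis-acid step at the end, where no proton source is present before the quench. LiAlH4 reduction of 10 should give [(2R,3S)-2-(3,4-dimethoxyphenyl)-3-(3,5-dimethoxyphenyl)-6-methoxy-2,3-dihydro-1-benzofuran-5-yl]methanol F5. MnO2 should give the cis aldehyde (2R,3S)-2-(3,4-dimethoxyphenyl)-3-(3,5-dimethoxyphenyl)-6-methoxy-2,3-dihydro-1-benzofuran-5-carbaldehyde F6. Horner–Wadsworth–Emmons reaction with 14 should give the cis heptamethyl ether (2R,3S)-2-(3,4-dimethoxyphenyl)-3-(3,5-dimethoxyphenyl)-5-[(E)-2-(3,5-dimethoxyphenyl)ethenyl]-6-methoxy-2,3-dihydro-1-benzofuran F7. BBr3 then cleaves the ethers while the C2–O1 bond ionises and re-closes to the trans ring, giving 16. If the silyl endgame is in use, the same treatment of F6 leads to F8.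

**Further compounds**

F1 | step 5 | methyl 2-(3,4-dimethoxyphenyl)-6-methoxy-1-benzofuran-5-carboxylate | COC(=O)c1cc2cc(-c3ccc(OC)c(OC)c3)oc2cc1OC
F2 | step 5 | methyl 3-bromo-2-(3,4-dimethoxyphenyl)-6-methoxy-1-benzofuran-5-carboxylate | COC(=O)c1cc2c(Br)c(-c3ccc(OC)c(OC)c3)oc2cc1OC
F3 | step 5 | methyl 2-(3,4-dimethoxyphenyl)-3-(3,5-dimethoxyphenyl)-6-methoxy-1-benzofuran-5-carboxylate | COC(=O)c1cc2c(-c3cc(OC)cc(OC)c3)c(-c3ccc(OC)c(OC)c3)oc2cc1OC
F4 | step 5 | racemic methyl cis-2-(3,4-dimethoxyphenyl)-3-(3,5-dimethoxyphenyl)-6-methoxy-2,3-dihydro-1-benzofuran-5-carboxylate (both enantiomers written) | COC(=O)c1cc2c(cc1OC)O[C@@H](c1ccc(OC)c(OC)c1)[C@H]2c1cc(OC)cc(OC)c1.COC(=O)c1cc2c(cc1OC)O[C@H](c1ccc(OC)c(OC)c1)[C@@H]2c1cc(OC)cc(OC)c1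
F5 | step 6 | [(2R,3S)-2-(3,4-dimethoxyphenyl)-3-(3,5-dimethoxyphenyl)-6-methoxy-2,3-dihydro-1-benzofuran-5-yl]methanol | OCc1cc2c(cc1OC)O[C@@H](c1ccc(OC)c(OC)c1)[C@H]2c1cc(OC)cc(OC)c1
F6 | step 6 | (2R,3S)-2-(3,4-dimethoxyphenyl)-3-(3,5-dimethoxyphenyl)-6-methoxy-2,3-dihydro-1-benzofuran-5-carbaldehyde | O=Cc1cc2c(cc1OC)O[C@@H](c1ccc(OC)c(OC)c1)[C@H]2c1cc(OC)cc(OC)c1
F7 | step 6 | (2R,3S)-2-(3,4-dimethoxyphenyl)-3-(3,5-dimethoxyphenyl)-5-[(E)-2-(3,5-dimethoxyphenyl)ethenyl]-6-methoxy-2,3-dihydro-1-benzofuran | COc1cc(OC)cc(/C=C/c2cc3c(cc2OC)O[C@@H](c2ccc(OC)c(OC)c2)[C@H]3c2cc(OC)cc(OC)c2)c1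
F8 | step 10 | (2S,3S)-2-(3,4-dihydroxyphenyl)-3-(3,5-dihydroxyphenyl)-6-hydroxy-2,3-dihydro-1-benzofuran-5-carbaldehyde | O=Cc1cc2c(cc1O)O[C@H](c1ccc(O)c(O)c1)[C@H]2c1cc(O)cc(O)c1
F9 | step 10 | (2S,3S)-2-[3,4-bis(tert-butyldimethylsilyloxy)phenyl]-3-[3,5-bis(tert-butyldimethylsilyloxy)phenyl]-6-(tert-butyldimethylsilyloxy)-2,3-dihydro-1-benzofuran-5-carbaldehyde | O=Cc1cc2c(cc1O[Si](C)(C)C(C)(C)C)O[C@H](c1ccc(O[Si](C)(C)C(C)(C)C)c(O[Si](C)(C)C(C)(C)C)c1)[C@H]2c1cc(O[Si](C)(C)C(C)(C)C)cc(O[Si](C)(C)C(C)(C)C)c1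
F10 | step 10 | 3,5-bis(tert-butyldimethylsilyloxy)benzaldehyde | O=Cc1cc(O[Si](C)(C)C(C)(C)C)cc(O[Si](C)(C)C(C)(C)C)c1
F11 | step 10 | [3,5-bis(tert-butyldimethylsilyloxy)phenyl]methanol | OCc1cc(O[Si](C)(C)C(C)(C)C)cc(O[Si](C)(C)C(C)(C)C)c1
F12 | step 10 | 3,5-bis(tert-butyldimethylsilyloxy)benzyl bromide | BrCc1cc(O[Si](C)(C)C(C)(C)C)cc(O[Si](C)(C)C(C)(C)C)c1
F13 | step 10 | diethyl [3,5-bis(tert-butyldimethylsilyloxy)benzyl]phosphonate | CCOP(=O)(Cc1cc(O[Si](C)(C)C(C)(C)C)cc(O[Si](C)(C)C(C)(C)C)c1)OCC
F14 | step 10 | (2S,3S)-2-[3,4-bis(tert-butyldimethylsilyloxy)phenyl]-3-[3,5-bis(tert-butyldimethylsilyloxy)phenyl]-5-[(E)-2-[3,5-bis(tert-butyldimethylsilyloxy)phenyl]ethenyl]-6-(tert-butyldimethylsilyloxy)-2,3-dihydro-1-benzofuran | CC(C)(C)[Si](C)(C)Oc1cc(O[Si](C)(C)C(C)(C)C)cc(/C=C/c2cc3c(cc2O[Si](C)(C)C(C)(C)C)O[C@H](c2ccc(O[Si](C)(C)C(C)(C)C)c(O[Si](C)(C)C(C)(C)C)c2)[C@H]3c2cc(O[Si](C)(C)C(C)(C)C)cc(O[Si](C)(C)C(C)(C)C)c2)c1
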